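The readings stem from a simulated flask for an exercise.

A molecule of L cannot end up as both J and Q, so each L that reacts takes one branch or the other, and the question is how those branches divide.

common to all: Z 1.2 mM (held)

| charge | L | temperature | remark | time |
|---|---|---|---|---|
| north-west | 52 mM | 10 °C | run made earlier |  |
| south-west | 81 mM | 21 °C | run made earlier |  |
| Monday's | 37 mM |  | at 5 °C until 4.0 min, from then on at 25 °C | 8.0 min |
| Thursday's | 37 mM | 25 °C |  | 8.0 min |
| Sunday's | 37 mM | 5 °C |  | 8.0 min |

| run | time / min | J / % | Q / % |
|---|---|---|---|
| north-west | 1.00 | 1.3 | 4.0 |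
| north-west | 2.00 | 4.0 | 7.8 |
| north-west | 3.00 | 5.7 | 12.3 |
| north-west | 4.00 | 7.5 | 15.5 |
| north-west | 6.00 | 10.3 | 22.4 |
| north-west | 8.00 | 13.6 | 28.4 |
| north-west | 12.0 | 18.6 | 39.3 |
| south-west | 0.500 | 0.3 | 1.7 |
| south-west | 0.833 | 2.2 | 3.7 |
| south-west | 1.33 | 2.3 | 4.4 |
| south-west | 2.00 | 4.1 | 7.1 |
| south-west | 3.00 | 5.1 | 10.0 |
| south-west | 4.00 | 7.5 | 14.8 |
| south-west | 6.00 | 9.3 | 22.3 |

(readings scatter by 0.5 percentage points)

- the analysis behind the earlier runs scatters by 0.5 percentage points, standard deviation
- at the start none of Z is in solution
- a reading or a percentage of J counts all its forms, free or not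

1. the flask with the highest share of J in all that became J or Q ("all alike" if they lie within 1.5 percentage points) (Monday's / Thursday's / Sunday's / all alike)
2. share of J in all that became J or Q, Monday's
3. share of J in all that became J or Q, Thursday's
4. share of J in all that became J or Q, Sunday's

*What would you read from the earlier runs?* I would read the share of J, s, meaning J divided by J plus Q, which is the usual selectivity. I add up each run's readings before dividing. The first south-west reading shows why: J is 0.3% against a scatter of 0.5 percentage points, so its share of 15.0% says little. Pooled, the north-west run gives 32.0% and the south-west run 32.5%. My carried value is their mean, the branch share s = 32.2%.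

*But L and temperature rose together between those runs. Couldn't two effects cancel?* For L, I can test that inside one flask. If the L lost is J plus Q, the north-west run has 77.0% of its L left at 4.00 min and 42.1% at 12.0 min, yet the share reads 32.6% and then 32.1%. Temperature stays open: the pooled shares differ by 0.5 points between the north-west run at 10 °C and the south-west run at 21 °C, and one reading scatters by 0.5 points, so I can read no direction.

*So what do you commit to?* I expect s in each new flask, with the warning that 5 °C and 25 °C lie outside the tested temperatures. J at any moment should then be s times the L lost.

The forecast gave 32% for Monday's, 32% for Thursday's and 32% for Sunday's, hence all alike, on the ground that “The share of J is flat in both runs”.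

    Z ⇌ G, rate k1*(csat - [G]) (kL = 5.10 /min)
    G + J ⇌ E, settled at all times (K = 320 /M, ΔH = −35.0 kJ/mol)
    L + G → Q (k = 170 /M/min, Ea = 36.0 kJ/mol)
    L + G → J (k = 80.0 /M/min, Ea = 35.0 kJ/mol)
    (constants at 25 °C)

The result is all alike: 32.2% in Monday's, 32.0% in Thursday's and 32.6% in Sunday's. From the coldest flask to the hottest, the step from L and G to J speeds up by a factor of 2.8 and the step from L and G to Q by a factor of 2.8, while conversion of L at the end runs from 41.4% in Sunday's to 66.4% in Thursday's. In Thursday's, s times the L lost gives 21.4% of J, and the flask holds 21.2%, with E counted in. In the flask like Sunday's but read at 20 min, 22% of the L remains, so s gives 25.1% of J, and that flask holds, with E counted in, 25.6%.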